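**Assumption:** the target is the enantiomer written in the SMILES, i.e. (2S,3S,4S,6S) at the oxane ring; compounds 2 and 4 are taken as catalogue items.

## Retrosynthetic overview

1. The chalcone C=C is made last by Claisen–Schmidt condensation of the aryl methyl ketone with 4-hydroxybenzaldehyde; the same base removes all acetates.
2. The oxane (the only ring built) is closed by a C–O bond: 6-endo, invertive attack of the C3 carbinol on the benzylic carbon of a cis-aryl epoxide (sets C2; C3–OH comes from the epoxide).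
3. The cis-epoxide is placed on the hindered face through a bromohydrin of the Z-styrene (from E→Z photoisomerisation); the carbinol comes from CBS reduction.
4. The C4 stereocentre and its aryl–C bond come from a new enantioselective warfarin-type Michael/Friedel–Crafts addition of the acetophenone to a diarylheptadienone.
5. The dienone comes from raspberry ketone and 4-hydroxycinnamaldehyde.

Heptane numbering used below: C3 = oxane C6, C5 = oxane C4, C6 = oxane C3, C7 = oxane C2.

## Route

Step 1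
Reactants: 1 4-(4-hydroxyphenyl)butan-2-one; 2 (E)-4-hydroxycinnamaldehyde
Product: 3 (4E,6E)-1,7-bis(4-hydroxyphenyl)hepta-4,6-dien-3-one
Conditions: pyrrolidine (0.3 equiv), AcOH (0.3 equiv), THF, rt, 36 h
Reagents that add atoms: none
Why: Enamine-mediated aldol condensation at the methyl group of the methyl ketone (the standard diarylheptanoid dienone condensation) gives the thermodynamic E,E-dienone and tolerates free phenols.

Step 2
Reactants: 3 (4E,6E)-1,7-bis(4-hydroxyphenyl)hepta-4,6-dien-3-one; 4 1-(2,4-dihydroxy-6-methoxyphenyl)ethanone (1.3 equiv)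
Product: 5 (5R,6E)-5-(3-acetyl-2,6-dihydroxy-4-methoxyphenyl)-1,7-bis(4-hydroxyphenyl)hept-6-en-3-one (isolated as its ring-chain hemiketal mixture)
Conditions: (R,R)-1,2-diphenylethylenediamine (20 mol %), AcOH (2 equiv), THF, 35 °C, 72 h
Reagents that add atoms: none
Why: Proposed new method: an enantioselective warfarin-type Michael/Friedel–Crafts alkylation with an acylphloroglucinol as C-nucleophile, in which one amine of the diamine forms an iminium ion with the C3 ketone of 3 and the other (protonated) amine hydrogen-bonds the acidic 4'-OH of 4, so that the ring carbon between the two hydroxyls (most nucleophilic because the C=O···HO chelate fixes an enol-like C3'=C4' bond and the 6'-OMe shields C5') adds 1,4 to one face of the β-carbon and sets the (R)-benzylic centre while the 6E-styrene stays conjugated (so no 1,6-attack) and the adduct is trapped as a hemiketal; the closest known chemistry is the diamine-catalysed enantioselective Michael addition of 4-hydroxycoumarin to benzylideneacetone (warfarin) and of naphthols to enones, and the catalyst enantiomer is chosen by that analogy (the (S,S)-catalyst is equally available if the sense is opposite).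

Step 3
Reactants: 5 (5R,6E)-5-(3-acetyl-2,6-dihydroxy-4-methoxyphenyl)-1,7-bis(4-hydroxyphenyl)hept-6-en-3-one
Product: 6 (5R,6E)-5-(3-acetyl-2,6-diacetoxy-4-methoxyphenyl)-1,7-bis(4-acetoxyphenyl)hept-6-en-3-one
Conditions: Ac2O (8 equiv), pyridine, DMAP (cat.), 40 °C
Reagents that add atoms: acetic anhydride, CC(=O)OC(C)=O
Why: DMAP-catalysed O-acetylation of all four phenols pulls the hemiketal equilibrium to the open-chain ketone (as acetylation of warfarin does), masks the two ortho-phenols that would otherwise open the epoxide later, and makes the C7 aryl a poor cation stabiliser.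

Step 4
Reactants: 6 (5R,6E)-5-(3-acetyl-2,6-diacetoxy-4-methoxyphenyl)-1,7-bis(4-acetoxyphenyl)hept-6-en-3-one
Product: 7 (5R,6Z)-5-(3-acetyl-2,6-diacetoxy-4-methoxyphenyl)-1,7-bis(4-acetoxyphenyl)hept-6-en-3-one
Conditions: fac-Ir(ppy)3 (1 mol %), 450 nm LEDs, degassed MeCN, rt; residual 6 recycled
Reagents that add atoms: none
Why: Triplet energy-transfer E→Z photoisomerisation of a β-alkylstyrene, which accumulates the Z-isomer because A(1,3) strain with the branched C5 twists its aryl out of conjugation so it is no longer sensitised; C5 is untouched.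

Step 5
Reactants: 7 (5R,6Z)-5-(3-acetyl-2,6-diacetoxy-4-methoxyphenyl)-1,7-bis(4-acetoxyphenyl)hept-6-en-3-one
Product: 9 (5S,6S,7R)-5-(3-acetyl-2,6-diacetoxy-4-methoxyphenyl)-1,7-bis(4-acetoxyphenyl)-6,7-epoxyheptan-3-one (cis-epoxide), via bromohydrin 8 (not isolated)
Conditions: NBS (1.1 equiv), THF–H2O 4:1, 0 °C; Na2S2O3 wash; then DBU (1.5 equiv), CH2Cl2, 0 °C
Reagents that add atoms: water, O; N-bromosuccinimide, O=C1CCC(=O)N1Br (its Br stays only in 8)
Why: Halohydrin route to an epoxide: in the A(1,3)-locked Z-alkene (C5–H in plane) Br+ adds to the face away from the di-ortho-substituted aryl, water opens the bromonium ion anti at the benzylic carbon, and DBU closes the ring with inversion at C6, which puts the cis-epoxide oxygen on the aryl-side face (6S,7R) that direct epoxidation would not reach.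

Step 6
Reactants: 9 (5S,6S,7R)-5-(3-acetyl-2,6-diacetoxy-4-methoxyphenyl)-1,7-bis(4-acetoxyphenyl)-6,7-epoxyheptan-3-one
Product: 10 (3S,5S,6S,7R)-5-(3-acetyl-2,6-diacetoxy-4-methoxyphenyl)-1,7-bis(4-acetoxyphenyl)-6,7-epoxyheptan-3-ol
Conditions: (R)-Me-CBS (20 mol %), catecholborane (1.5 equiv), toluene, −78 °C; pH 7 buffer work-up
Reagents that add atoms: none
Why: Corey–Bakshi–Shibata reduction, in which the dialkyl ketone reacts faster than the twisted di-ortho-substituted aryl ketone and the (R)-catalyst, treating the β-branched C4 side as the large group, delivers hydride to give the 3S carbinol (the minor 3R epimer is removed on silica).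

Step 7
Reactants: 10 (3S,5S,6S,7R)-5-(3-acetyl-2,6-diacetoxy-4-methoxyphenyl)-1,7-bis(4-acetoxyphenyl)-6,7-epoxyheptan-3-ol
Product: 11 1-{2,4-diacetoxy-3-[(2S,3S,4S,6S)-2-(4-acetoxyphenyl)-6-[2-(4-acetoxyphenyl)ethyl]-3-hydroxyoxan-4-yl]-6-methoxyphenyl}ethanone
Conditions: CSA (10 mol %), CH2Cl2, −20 → 0 °C
Reagents that add atoms: none
Why: Acid-catalysed 6-endo hydroxy-epoxide cycloetherification, in which aryl π-activation directs the C3–OH to the benzylic carbon and the acetoxy-deactivated aryl keeps the opening SN2, so C7 is inverted to give oxane C2 (S) with an axial aryl and the C6–O bond is kept as the 3S hydroxyl, through a chair with the C4-aryl, C6 side chain and epoxide oxygen equatorial.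

Step 8
Reactants: 11 1-{2,4-diacetoxy-3-[(2S,3S,4S,6S)-2-(4-acetoxyphenyl)-6-[2-(4-acetoxyphenyl)ethyl]-3-hydroxyoxan-4-yl]-6-methoxyphenyl}ethanone; 12 4-hydroxybenzaldehyde (3 equiv)
Product: 14 (E)-1-{2,4-dihydroxy-3-[(2S,3S,4S,6S)-3-hydroxy-2-(4-hydroxyphenyl)-6-[2-(4-hydroxyphenyl)ethyl]oxan-4-yl]-6-methoxyphenyl}-3-(4-hydroxyphenyl)prop-2-en-1-one, via deacetylated ketone 13 (not isolated)
Conditions: KOH (50 % aq.), EtOH, rt, 36 h, argon; neutralise to pH 6 with AcOH at 0 °C
Reagents that add atoms: none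
Why: Saponification of the four aryl acetates followed by Claisen–Schmidt condensation of the aryl methyl ketone (as in helichrysetin-type chalcone syntheses) gives the E-enone, and the non-acidic work-up avoids ionisation and epimerisation of the 4-hydroxybenzylic ether at C2.

## Compound list

1 | 4-(4-hydroxyphenyl)butan-2-one (raspberry ketone) | CC(=O)CCc1ccc(O)cc1 | starting material
2 | (E)-3-(4-hydroxyphenyl)prop-2-enal (4-hydroxycinnamaldehyde) | O=C/C=C/c1ccc(O)cc1 | starting material
3 | (4E,6E)-1,7-bis(4-hydroxyphenyl)hepta-4,6-dien-3-one | O=C(CCc1ccc(O)cc1)/C=C/C=C/c1ccc(O)cc1 | intermediate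
4 | 1-(2,4-dihydroxy-6-methoxyphenyl)ethanone | CC(=O)c1c(O)cc(O)cc1OC | starting material
5 | (5R,6E)-5-(3-acetyl-2,6-dihydroxy-4-methoxyphenyl)-1,7-bis(4-hydroxyphenyl)hept-6-en-3-one (open form; exists mainly as cyclic hemiketals) | COc1cc(O)c([C@@H](/C=C/c2ccc(O)cc2)CC(=O)CCc2ccc(O)cc2)c(O)c1C(C)=O | intermediate
6 | (5R,6E)-5-(3-acetyl-2,6-diacetoxy-4-methoxyphenyl)-1,7-bis(4-acetoxyphenyl)hept-6-en-3-one | COc1cc(OC(C)=O)c([C@@H](/C=C/c2ccc(OC(C)=O)cc2)CC(=O)CCc2ccc(OC(C)=O)cc2)c(OC(C)=O)c1C(C)=O | intermediate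
7 | (5R,6Z)-5-(3-acetyl-2,6-diacetoxy-4-methoxyphenyl)-1,7-bis(4-acetoxyphenyl)hept-6-en-3-one | COc1cc(OC(C)=O)c([C@@H](/C=C\c2ccc(OC(C)=O)cc2)CC(=O)CCc2ccc(OC(C)=O)cc2)c(OC(C)=O)c1C(C)=O | intermediate
8 | (5S,6R,7R)-5-(3-acetyl-2,6-diacetoxy-4-methoxyphenyl)-1,7-bis(4-acetoxyphenyl)-6-bromo-7-hydroxyheptan-3-one | COc1cc(OC(C)=O)c([C@@H]([C@@H](Br)[C@H](O)c2ccc(OC(C)=O)cc2)CC(=O)CCc2ccc(OC(C)=O)cc2)c(OC(C)=O)c1C(C)=O | intermediate
9 | (5S,6S,7R)-5-(3-acetyl-2,6-diacetoxy-4-methoxyphenyl)-1,7-bis(4-acetoxyphenyl)-6,7-epoxyheptan-3-one (cis-epoxide) | COc1cc(OC(C)=O)c([C@@H]([C@@H]2O[C@@H]2c3ccc(OC(C)=O)cc3)CC(=O)CCc2ccc(OC(C)=O)cc2)c(OC(C)=O)c1C(C)=O | intermediate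
10 | (3S,5S,6S,7R)-5-(3-acetyl-2,6-diacetoxy-4-methoxyphenyl)-1,7-bis(4-acetoxyphenyl)-6,7-epoxyheptan-3-ol | COc1cc(OC(C)=O)c([C@@H]([C@@H]2O[C@@H]2c3ccc(OC(C)=O)cc3)C[C@@H](O)CCc2ccc(OC(C)=O)cc2)c(OC(C)=O)c1C(C)=O | intermediate
11 | 1-{2,4-diacetoxy-3-[(2S,3S,4S,6S)-2-(4-acetoxyphenyl)-6-[2-(4-acetoxyphenyl)ethyl]-3-hydroxyoxan-4-yl]-6-methoxyphenyl}ethanone | COc1cc(OC(C)=O)c([C@@H]2C[C@H](CCc3ccc(OC(C)=O)cc3)O[C@@H](c3ccc(OC(C)=O)cc3)[C@H]2O)c(OC(C)=O)c1C(C)=O | intermediate
12 | 4-hydroxybenzaldehyde | O=Cc1ccc(O)cc1 | starting material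
13 | 1-{2,4-dihydroxy-3-[(2S,3S,4S,6S)-3-hydroxy-2-(4-hydroxyphenyl)-6-[2-(4-hydroxyphenyl)ethyl]oxan-4-yl]-6-methoxyphenyl}ethanone | COc1cc(O)c([C@@H]2C[C@H](CCc3ccc(O)cc3)O[C@@H](c3ccc(O)cc3)[C@H]2O)c(O)c1C(C)=O | intermediate
14 | (E)-1-{2,4-dihydroxy-3-[(2S,3S,4S,6S)-3-hydroxy-2-(4-hydroxyphenyl)-6-[2-(4-hydroxyphenyl)ethyl]oxan-4-yl]-6-methoxyphenyl}-3-(4-hydroxyphenyl)prop-2-en-1-one | COc1cc(O)c([C@@H]2C[C@H](CCc3ccc(O)cc3)O[C@@H](c3ccc(O)cc3)[C@H]2O)c(O)c1C(=O)/C=C/c1ccc(O)cc1 | target

## Step count and risks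

Total step count: 8. Longest linear sequence: 8 steps (1 and 2 to 14).

The three steps most likely to fail are steps 2, 6 and 7.

**Step 2 (the proposed new step).** The risks are the site of attack on the arene (C3' versus C5'), 1,4- versus 1,6-addition, a second alkylation, and the level and sense of enantioselectivity. The fallback uses known chemistry; it sets out from 3 and 4 and comes back at 6. The same C–C bond is made without asymmetric induction by the classical base-mediated Michael addition of an acylphloroglucinol to an enone (piperidine/AcOH or Et3N, EtOH, 50 °C), which gives the racemic adduct F1. Acetylation as in step 3 gives the racemic tetraacetate F2. Preparative chiral SFC then separates 6 from its (5S)-enantiomer F3, which is discarded.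

**Step 6.** The ketone is flanked by two methylene groups, so catalyst control may be modest, and the aryl ketone could be touched. The fallback sets out from 9 and comes back at 10, and replaces catalyst control by separation and recycling. Ketone 9 is reduced without a chiral reagent (Zn(BH4)2, Et2O, −20 °C) to 10 and its (3R)-epimer F4. The two diastereomers are separated on silica, and F4 is returned to 9 with Dess–Martin periodinane/NaHCO3 and reduced again.

**Step 7.** A cis-epoxide must place the aryl group axially in the endo transition state, so 5-exo closure at C6 can compete, and any SN1 character would erode C2. The fallback sets out from 10 and comes back at 13; it accepts the 5-exo mode and corrects the ring size afterwards. The 5-exo product formed from 10 under the step 7 acid is the tetrahydrofuran F5 (O-3 bonded to C6 with inversion, benzylic carbinol unchanged). ClCH2SO2Cl and 2,6-lutidine (CH2Cl2, 0 °C) convert it to the benzylic chloromethanesulfonate F6. Zn(OAc)2 in aqueous dioxane at 50 °C then effects the Nakata-type ring expansion: the ring oxygen displaces the sulfonate at C7 with inversion to a bicyclic oxiranium ion, and acetate opens it at C6 with inversion, giving the oxane 3-O-acetate F7. F7 has the same configuration at all four centres as 11. It is put into step 8 unchanged, where KOH removes its five acetates to give 13 and then 14.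

## Further compounds

F1 | step 2 | racemic 5-(3-acetyl-2,6-dihydroxy-4-methoxyphenyl)-1,7-bis(4-hydroxyphenyl)hept-6(E)-en-3-one | COc1cc(O)c(C(/C=C/c2ccc(O)cc2)CC(=O)CCc2ccc(O)cc2)c(O)c1C(C)=O
F2 | step 2 | racemic tetraacetate of F1 | COc1cc(OC(C)=O)c(C(/C=C/c2ccc(OC(C)=O)cc2)CC(=O)CCc2ccc(OC(C)=O)cc2)c(OC(C)=O)c1C(C)=O
F3 | step 2 | (5S,6E)-enantiomer of 6 | COc1cc(OC(C)=O)c([C@H](/C=C/c2ccc(OC(C)=O)cc2)CC(=O)CCc2ccc(OC(C)=O)cc2)c(OC(C)=O)c1C(C)=O
F4 | step 6 | (3R)-epimer of 10 | COc1cc(OC(C)=O)c([C@@H]([C@@H]2O[C@@H]2c3ccc(OC(C)=O)cc3)C[C@H](O)CCc2ccc(OC(C)=O)cc2)c(OC(C)=O)c1C(C)=O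
F5 | step 7 | 5-exo tetrahydrofuran: 2-[(4-acetoxyphenyl)(hydroxy)methyl]-3-(3-acetyl-2,6-diacetoxy-4-methoxyphenyl)-5-[2-(4-acetoxyphenyl)ethyl]oxolane | COc1cc(OC(C)=O)c([C@@H]2C[C@H](CCc3ccc(OC(C)=O)cc3)O[C@H]2[C@H](O)c3ccc(OC(C)=O)cc3)c(OC(C)=O)c1C(C)=O
F6 | step 7 | chloromethanesulfonate of F5 | COc1cc(OC(C)=O)c([C@@H]2C[C@H](CCc3ccc(OC(C)=O)cc3)O[C@H]2[C@H](OS(=O)(=O)CCl)c3ccc(OC(C)=O)cc3)c(OC(C)=O)c1C(C)=O
F7 | step 7 | 3-O-acetate of 11 (pentaacetate) | COc1cc(OC(C)=O)c([C@@H]2C[C@H](CCc3ccc(OC(C)=O)cc3)O[C@@H](c3ccc(OC(C)=O)cc3)[C@H]2OC(C)=O)c(OC(C)=O)c1C(C)=O
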